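**Plan**

1. Ring locants used below: C1 = quaternary ring carbon (CH3, CH2O), C2 = CH(CH3), C3 and C4 = CH2, C5 = ring carbon of the C=CMe2 unit, C6 = ring CH carrying the three-carbon aldehyde chain.
2. Retrosynthesis: cut the neopentyl aryl ether O–CH2 (isofraxidin plus a neopentyl alcohol); then cut the ring bond C1–C6 together with the CH2–O bond by a retro magnesium-ene/oxygenation; then cut the open chain at C5=C6 (Horner–Wadsworth–Emmons), at the two C–CH3 bonds of the future isopropylidene (MeLi), at C4–C5 (phosphonate alkylation) and at C1–C2 (conjugate addition to ethyl crotonate).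
3. Forward: the acyclic C17 chain is joined linearly, the only carbocycle closes in step 9, the purchased coumarin is attached afterwards and the aldehyde is unmasked last.
4. Stereochemistry: C2 is set by (R)-BINAP/rhodium catalysis in step 1; C1 and C6 are both set in step 9 by substrate control from C2 through a chair-like bicyclic ene transition state.
5. Enabling feature: the array O–CH2–C1–C6–C5=CMe2 (an exocyclic tetrasubstituted alkene at C5, C6 allylic, C1 homoallylic and bearing the CH2O carbon) is the retron of a metallo-ene reaction. An allylmagnesium spanning C6–C5–CMe2 adds across a C1=CH2 alkene and leaves the C–Mg bond exactly where the ether oxygen sits.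

Key step: step 9

Remark: the trisubstituted alkene of the open-chain intermediates may be carried as an E/Z mixture and the allylic chloride as a mixture of allylic isomers and epimers, because all of them should give one rapidly equilibrating allylmagnesium species.

**Step 1**
Reactants: 1 ethyl (E)-but-2-enoate; 2 potassium trifluoro(prop-1-en-2-yl)borate
Product: 3 ethyl (3S)-3,4-dimethylpent-4-enoate
Conditions: [Rh(cod)2]BF4 (3 mol %), (R)-BINAP (3.3 mol %), toluene/H2O 10:1, 100 °C
Reagents that add atoms: none
Why: Rhodium-catalysed asymmetric conjugate addition (Hayashi–Miyaura type) of an alkenyl trifluoroborate to an (E)-enoate; the (R)-BINAP–Rh–alkenyl species should insert the enoate with the facial sense known for arylation of (E)-crotonates, giving the (S)-configured β-carbon that becomes C2.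

**Step 2**
Reactants: 3 ethyl (3S)-3,4-dimethylpent-4-enoate
Product: 4 (3S)-3,4-dimethylpent-4-en-1-ol
Conditions: LiAlH4, Et2O, 0 °C; aq. NaOH work-up
Reagents that add atoms: none
Why: Hydride reduction of an ester to the primary alcohol; the isolated alkene and the stereocenter are not touched.

**Step 3**
Reactants: 4 (3S)-3,4-dimethylpent-4-en-1-ol
Product: 5 (3S)-5-iodo-2,3-dimethylpent-1-ene
Conditions: I2, PPh3, imidazole, CH2Cl2, 0 °C to rt
Reagents that add atoms: iodine II
Why: Appel-type iodination through the alkoxyphosphonium salt with SN2 displacement at the primary carbon, remote from the stereocenter.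

**Step 4**
Reactants: 5 (3S)-5-iodo-2,3-dimethylpent-1-ene; 6 triethyl phosphonoacetate
Product: 7 ethyl (5S)-2-(diethoxyphosphoryl)-5,6-dimethylhept-6-enoate (both epimers at C2 of the heptenoate)
Conditions: NaH, DMSO, rt; then 5, 60 °C (6 in 1.5-fold excess)
Reagents that add atoms: none
Why: SN2 C-alkylation of the sodium salt of the phosphonoacetate by a primary iodide; the excess of 6 should suppress dialkylation, and the new centre is lost in step 6.

**Step 5**
Reactants: 8 methyl 4,4-dimethoxybutanoate
Product: 9 4,4-dimethoxybutanal
Conditions: i-Bu2AlH (1.05 equiv), CH2Cl2, −78 °C; aq. potassium sodium tartrate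
Reagents that add atoms: none
Why: Partial reduction of a methyl ester through the tetrahedral aluminium hemiacetal, which is stable at −78 °C and releases the aldehyde on work-up; the acetal is inert.

**Step 6**
Reactants: 7 ethyl (5S)-2-(diethoxyphosphoryl)-5,6-dimethylhept-6-enoate; 9 4,4-dimethoxybutanal
Product: 10 ethyl (2E,5S)-2-(4,4-dimethoxybutylidene)-5,6-dimethylhept-6-enoate
Conditions: NaH, THF, 0 °C to rt
Reagents that add atoms: none
Why: Horner–Wadsworth–Emmons olefination of an α-alkylated phosphonoacetate with an aliphatic aldehyde forms the C5=C6 bond; the E isomer is expected to predominate and the geometry is of no consequence later.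

**Step 7**
Reactants: 10 ethyl (2E,5S)-2-(4,4-dimethoxybutylidene)-5,6-dimethylhept-6-enoate
Product: 11 (3E)-3-[(3S)-3,4-dimethylpent-4-en-1-yl]-7,7-dimethoxy-2-methylhept-3-en-2-ol
Conditions: MeLi (3 equiv), Et2O, −78 to 0 °C; aq. NH4Cl
Reagents that add atoms: methyllithium [Li]C
Why: Double 1,2-addition of methyllithium to the ester gives the tertiary allylic alcohol and installs both methyl groups of the future isopropylidene; the α-branched, β-substituted enoate disfavours conjugate addition.

**Step 8**
Reactants: 11 (3E)-3-[(3S)-3,4-dimethylpent-4-en-1-yl]-7,7-dimethoxy-2-methylhept-3-en-2-ol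
Product: 12 (3S)-6-(1-chloro-4,4-dimethoxybutyl)-2,3,7-trimethylocta-1,6-diene (epimers at the chlorinated carbon)
Conditions: SOCl2, 2,6-lutidine, Et2O, −30 to 0 °C
Reagents that add atoms: thionyl chloride O=S(Cl)Cl
Why: Chlorination of a tertiary allylic alcohol through its chlorosulfite with allylic transposition (SNi′) should give the secondary chloride with the tetrasubstituted alkene; the base buffers HCl to protect the acetal, and any tertiary allylic isomer serves equally in step 9.

**Step 9**
Reactants: 12 (3S)-6-(1-chloro-4,4-dimethoxybutyl)-2,3,7-trimethylocta-1,6-diene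
Product: 15 [(1S,2S,6S)-2-(3,3-dimethoxypropyl)-1,6-dimethyl-3-(propan-2-ylidene)cyclohexyl]methanol, via allylmagnesium chloride 13 (not isolated), via cyclised neopentyl-type alkylmagnesium chloride 14 (not isolated)
Conditions: Mg powder (activated), THF, −65 °C; then 70 °C (sealed vessel); then dry O2, −78 °C; aq. NH4Cl/Na2SO3
Reagents that add atoms: dioxygen O=O
Why: Magnesium inserts into the allylic C–Cl bond to give the fluxional allylmagnesium chloride 13; on warming, its less substituted terminus C6 bonds to the internal carbon C1 of the isopropenyl group while magnesium passes from the CMe2 terminus to the terminal CH2 through a six-centre suprafacial array, and O2 then turns the new primary C–Mg bond of 14 into C–OH. The closest known reaction type is the intramolecular type 2 magnesium-ene cyclisation of 2-(alkenyl)allylmagnesium chlorides (enophile tethered to the central allyl carbon) followed by electrophilic trapping. The cyclohexane closes in the 6-exo-trig mode on the 1,1-disubstituted alkene, the six-centre array and the forming ring making a bicyclo[3.3.1]-like transition state with a chair carbocycle. At C1 the CH2Mg carbon is held over the ring by the magnesium bridge to CMe2 and so must become axial, leaving CH3 equatorial; at C6 the acetal chain stays on the allyl side cis to C4 and away from CMe2, which makes it axial and anti to CH2Mg; the C2 methyl group takes the equatorial site of this chair (the other fold would put it 1,3-diaxial to the C6 chain), so (S)-C2 should relay to (1S,6S) in the ring locants of the plan. The step needs bonding at C6 and not at the CMe2 terminus, which should be secured because the alternative would join two fully substituted carbons and give the less substituted alkene; it also needs the acetal to stay inert, which THF as donor solvent should secure.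

**Step 10**
Reactants: 15 [(1S,2S,6S)-2-(3,3-dimethoxypropyl)-1,6-dimethyl-3-(propan-2-ylidene)cyclohexyl]methanol; 16 7-hydroxy-6,8-dimethoxy-2H-chromen-2-one (isofraxidin)
Product: 17 7-{[(1S,2S,6S)-2-(3,3-dimethoxypropyl)-1,6-dimethyl-3-(propan-2-ylidene)cyclohexyl]methoxy}-6,8-dimethoxy-2H-chromen-2-one
Conditions: Bu3P=CHCN (cyanomethylenetributylphosphorane), toluene, 110 °C
Reagents that add atoms: none
Why: Mitsunobu-type etherification with the Tsunoda ylide, which tolerates the heating a neopentyl alkoxyphosphonium needs; the acidic coumarin phenol is the nucleophile, SN2 occurs at the exocyclic CH2, and no stereocenter is involved.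

**Step 11**
Reactants: 17 7-{[(1S,2S,6S)-2-(3,3-dimethoxypropyl)-1,6-dimethyl-3-(propan-2-ylidene)cyclohexyl]methoxy}-6,8-dimethoxy-2H-chromen-2-one
Product: 18 3-[(1S,2S,3S)-2-{[(6,8-dimethoxy-2-oxo-2H-chromen-7-yl)oxy]methyl}-2,3-dimethyl-6-(propan-2-ylidene)cyclohexyl]propanal
Conditions: PPTS, acetone/H2O, 40 °C
Reagents that add atoms: water O
Why: Mild acid-catalysed hydrolysis of the dimethyl acetal releases the aldehyde; the lactone, the aryl ether and the tetrasubstituted alkene should survive these conditions, and the C6 stereocenter is not α to the carbonyl.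

**Compound list**

1 | ethyl (E)-but-2-enoate | C/C=C/C(=O)OCC | starting material
2 | potassium trifluoro(prop-1-en-2-yl)borate | C=C(C)[B-](F)(F)F.[K+] | starting material
3 | ethyl (3S)-3,4-dimethylpent-4-enoate | C=C(C)[C@@H](C)CC(=O)OCC | intermediate
4 | (3S)-3,4-dimethylpent-4-en-1-ol | C=C(C)[C@@H](C)CCO | intermediate
5 | (3S)-5-iodo-2,3-dimethylpent-1-ene | C=C(C)[C@@H](C)CCI | intermediate
6 | triethyl phosphonoacetate | CCOC(=O)CP(=O)(OCC)OCC | starting material
7 | ethyl (5S)-2-(diethoxyphosphoryl)-5,6-dimethylhept-6-enoate | CCOC(=O)C(CC[C@H](C)C(C)=C)P(=O)(OCC)OCC | intermediate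
8 | methyl 4,4-dimethoxybutanoate | COC(=O)CCC(OC)OC | starting material
9 | 4,4-dimethoxybutanal | O=CCCC(OC)OC | intermediate
10 | ethyl (2E,5S)-2-(4,4-dimethoxybutylidene)-5,6-dimethylhept-6-enoate | CCOC(=O)/C(CC[C@H](C)C(C)=C)=C/CCC(OC)OC | intermediate
11 | (3E)-3-[(3S)-3,4-dimethylpent-4-en-1-yl]-7,7-dimethoxy-2-methylhept-3-en-2-ol | CC(C)(O)/C(CC[C@H](C)C(C)=C)=C/CCC(OC)OC | intermediate
12 | (3S)-6-(1-chloro-4,4-dimethoxybutyl)-2,3,7-trimethylocta-1,6-diene | C=C(C)[C@@H](C)CCC(=C(C)C)C(Cl)CCC(OC)OC | intermediate
13 | allylmagnesium chloride from 12 (drawn with Mg on C6; in 1,3-equilibrium with the CMe2-bound form) | C=C(C)[C@@H](C)CCC(=C(C)C)C([Mg]Cl)CCC(OC)OC | intermediate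
14 | {[(1S,2S,6S)-2-(3,3-dimethoxypropyl)-1,6-dimethyl-3-(propan-2-ylidene)cyclohexyl]methyl}magnesium chloride | Cl[Mg]C[C@@]1(C)[C@@H](C)CCC(=C(C)C)[C@@H]1CCC(OC)OC | intermediate
15 | [(1S,2S,6S)-2-(3,3-dimethoxypropyl)-1,6-dimethyl-3-(propan-2-ylidene)cyclohexyl]methanol | OC[C@@]1(C)[C@@H](C)CCC(=C(C)C)[C@@H]1CCC(OC)OC | intermediate
16 | 7-hydroxy-6,8-dimethoxy-2H-chromen-2-one (isofraxidin) | COc1cc2ccc(=O)oc2c(OC)c1O | starting material
17 | 7-{[(1S,2S,6S)-2-(3,3-dimethoxypropyl)-1,6-dimethyl-3-(propan-2-ylidene)cyclohexyl]methoxy}-6,8-dimethoxy-2H-chromen-2-one | COc1cc2ccc(=O)oc2c(OC)c1OC[C@@]1(C)[C@@H](C)CCC(=C(C)C)[C@@H]1CCC(OC)OC | intermediate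
18 | 3-[(1S,2S,3S)-2-{[(6,8-dimethoxy-2-oxo-2H-chromen-7-yl)oxy]methyl}-2,3-dimethyl-6-(propan-2-ylidene)cyclohexyl]propanal | COc1cc2ccc(=O)oc2c(OC)c1OC[C@@]1(C)[C@@H](C)CCC(=C(C)C)[C@@H]1CCC=O | target

**Step count**

Total steps: 11. Longest linear sequence: 10 steps (steps 1 to 4 and 6 to 11).

**Steps most likely to fail**

Step 9. The allyl unit may bond through its CMe2 terminus instead of C6. The hindered 1,1-disubstituted alkene may also insert too slowly, so that Wurtz coupling or protonation of the allyl Grignard reagent takes over. Fallback: setting out from 11, the tertiary alcohol would be converted (n-BuLi, ClCO2Me, THF) into the methyl carbonate F1. The isopropenyl group would then be hydroborated and oxidised (9-BBN; NaBO3·4H2O) to the primary alcohol F2, and this oxidised (Dess–Martin periodinane) to the α-methyl aldehyde F3. Pd(PPh3)4 and pyrrolidine in DMSO (enamine catalysis combined with allyl ionisation by zerovalent palladium, an intramolecular Tsuji–Trost α-allylation of an aldehyde) should close the same C1–C6 bond by attack of the enamine on the less substituted allyl terminus, giving the cyclised aldehyde F4. Reduction with NaBH4 in MeOH would come back to the route at 15. Stereocontrol at C1 and C6 is less well defined in this polar closure, so diastereomers may have to be separated at this stage.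

Step 10. Displacement at the neopentyl alkoxyphosphonium carbon may be too slow, so that the alcohol is recovered or consumed by side reactions of the ylide. Fallback: setting out from 16, triflation (Tf2O, pyridine, CH2Cl2) would give the aryl triflate F5. A palladium-catalysed C–O cross-coupling of F5 with alcohol 15 (Pd2(dba)3, tBuBrettPhos, Cs2CO3, toluene, 90 °C) makes the bond at the aryl carbon instead of the hindered CH2 and comes back to the route at 17.

Step 8. Ionisation of the tertiary allylic chlorosulfite may end in elimination, and HCl may cleave the acetal. Fallback: setting out from 11, deliberate dehydration (Burgess reagent, benzene, 50 °C; only the methyl groups carry β-hydrogens) would give the 1,3-diene F6. Hydromagnesiation catalysed by Cp2TiCl2 with i-BuMgCl in Et2O should add H to the terminal CH2 of the diene and give the allylmagnesium chloride without any halide. This comes back to the route at 13, which is then heated and oxygenated as in step 9.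

**Further compounds**

F1 | step 9 | (3E)-3-[(3S)-3,4-dimethylpent-4-en-1-yl]-7,7-dimethoxy-2-methylhept-3-en-2-yl methyl carbonate | COC(=O)OC(C)(C)/C(CC[C@H](C)C(C)=C)=C/CCC(OC)OC
F2 | step 9 | (3E)-3-[(3S)-5-hydroxy-3,4-dimethylpentyl]-7,7-dimethoxy-2-methylhept-3-en-2-yl methyl carbonate | COC(=O)OC(C)(C)/C(CC[C@H](C)C(C)CO)=C/CCC(OC)OC
F3 | step 9 | (3E)-3-[(3S)-3,4-dimethyl-5-oxopentyl]-7,7-dimethoxy-2-methylhept-3-en-2-yl methyl carbonate | COC(=O)OC(C)(C)/C(CC[C@H](C)C(C)C=O)=C/CCC(OC)OC
F4 | step 9 | (1S,2S,6S)-2-(3,3-dimethoxypropyl)-1,6-dimethyl-3-(propan-2-ylidene)cyclohexane-1-carbaldehyde | O=C[C@@]1(C)[C@@H](C)CCC(=C(C)C)[C@@H]1CCC(OC)OC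
F5 | step 10 | 6,8-dimethoxy-2-oxo-2H-chromen-7-yl trifluoromethanesulfonate | COc1cc2ccc(=O)oc2c(OC)c1OS(=O)(=O)C(F)(F)F
F6 | step 8 | (3S,6E)-6-(4,4-dimethoxybutylidene)-2,3,7-trimethylocta-1,7-diene | C=C(C)/C(CC[C@H](C)C(C)=C)=C/CCC(OC)OC
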